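Atoms are numbered C1–C2–C3–C9–C13 (ring C), C3–C4–C8–C9 (cyclobutane), C4–C5–C6–C7–C8 (ring A) and C9–O10–C11–C12–C13 (lactone). The route rests on cutting C3–CH3 and C9–O10: these adjacent, fully substituted cyclobutane carbons carry methyl and oxygen on the face opposite ring A, and a planar C3=C9 enone is open only there. One operation, cuprate methylation at C3 then oxidation of the C9=C13 enol ether, sets both centres and the cis-syn-cis array. The precursor is a tricyclic enone: ring A a plain C5=C6 cyclopentene, cyclobutene C3=C9 shared with ring C, C13 ketone, from enantiopure bicyclo[3.2.0]hept-2-en-6-one.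

Key step: step 7

Remarks on the chemistry
- Assumption: the (1R,5S) ketone and ethyl 2-(diethoxyphosphoryl)acrylate are taken as catalogue compounds.
- Stereochemical reading of the target: rings A and C lie on the same face of the cyclobutane. C3–CH3, O10, C1–O and C5–O are on the convex faces. At C7 the hydroxyl is exo and the methyl endo.
- Ring A stays a C5=C6 olefin until ring C is built. Unsaturation or a carbonyl next to C8 would acidify C8–H and misdirect enolisation of the C9 ketone.
- The 1-acylcyclobutanol formed in the key step can ring-expand by an acyloin shift under alkoxide-forming base, so C1 is oxygenated through soft enolisation.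
- C12 must arrive with its oxygenated carbon attached, so a 2-(alkoxymethyl)phosphonoacetate is used; a plain phosphonoacetate would leave C12–H.
- The C7 carbinol is made by radical hydration of a methylene group. A methyl nucleophile would attack a C7 ketone from the exo face and give the wrong epimer.

Step 1
Reactants: 1 (1R,5S)-bicyclo[3.2.0]hept-2-en-6-one
Product: 2 N,N-dimethylhydrazone of 1
Conditions: Me2NNH2, AcOH (cat.), MgSO4, EtOH, rt
Reagents that add atoms: 1,1-dimethylhydrazine, CN(C)N
Why: Hydrazone formation on the strained, unhindered cyclobutanone is fast and turns a self-condensing ketone into a metalloenamine precursor, with C4 and C8 untouched.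

Step 2
Reactants: 2 N,N-dimethylhydrazone of 1; 3 2-(2-bromoethyl)-1,3-dioxolane
Product: 5 C3-alkylated cyclobutanone, via alkylated hydrazone 4 (not isolated)
Conditions: LDA, THF, −78 → 0 °C; 3, −78 °C → rt; then CuCl2, THF/aq. phosphate buffer (pH 7), rt
Reagents that add atoms: water, O
Why: Hydrazone azaenolate alkylation (LDA removes a C3 methylene proton, not the bridgehead C8–H) should couple with an unactivated primary bromide where a cyclobutanone enolate would self-condense, and neutral CuCl2-assisted hydrolysis frees the ketone with the dioxolane intact; the new C3 centre (chain exo) is erased in step 3.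

Step 3
Reactants: 5 C3-alkylated cyclobutanone
Product: 6 C3=C9 cyclobutenyl triflate
Conditions: LDA, THF, −78 °C; PhNTf2, −78 → 0 °C
Reagents that add atoms: N-phenylbis(trifluoromethanesulfonimide), O=S(=O)(N(c1ccccc1)S(=O)(=O)C(F)(F)F)C(F)(F)F
Why: Enolate O-sulfonylation, in which enolisation toward C8 would put a double bond at a ring-fusion atom of the bicyclo[3.2.0] core and is strongly disfavoured, so the tetrasubstituted C3=C9 enol triflate should form; no stereocentre is created.

Step 4
Reactants: 6 C3=C9 cyclobutenyl triflate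
Product: 7 triflate aldehyde
Conditions: 2 M HCl, THF, rt
Reagents that add atoms: water, O
Why: Acid-catalysed acetal hydrolysis, to which the alkenyl triflate and the isolated ring A olefin are inert.

Step 5
Reactants: 7 triflate aldehyde
Product: 8 tricyclic allylic alcohol
Conditions: CrCl2 (6 equiv), NiCl2 (2 mol%), DMF, rt, high dilution
Reagents that add atoms: none
Why: Intramolecular Nozaki–Hiyama–Kishi reaction, in which zerovalent nickel inserts into the C9–OTf bond and the derived alkenylchromium adds 5-exo-trig to the tethered aldehyde, closing ring C at C9–C13; the C13 carbinol configuration does not matter because it is oxidised next.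

Step 6
Reactants: 8 tricyclic allylic alcohol
Product: 9 tricyclic enone
Conditions: Dess–Martin periodinane, NaHCO3, CH2Cl2, 0 °C
Reagents that add atoms: none
Why: Buffered Dess–Martin oxidation of the allylic alcohol is non-basic, so the doubly allylic C4–H is left alone, and the C5=C6 olefin cannot move into conjugation without a ring-fusion double bond; the strained enone is used at once.

Step 7
Reactants: 9 tricyclic enone; 10 methyllithium
Product: 13 C3-methyl C9-hydroxy tricyclic C13 ketone, via silyl enol ether 11 (not isolated), via silyloxy epoxide 12 (not isolated)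
Conditions: 10 (2 equiv), CuI, Et2O, 0 °C; 9, Me3SiCl, THF, −78 °C; Et3N/pentane, filtration; DMDO (1.05 equiv), acetone/CH2Cl2, −78 °C; aq. citric acid, THF, 0 °C
Reagents that add atoms: dimethyldioxirane, CC1(C)OO1; chlorotrimethylsilane, C[Si](C)(C)Cl (in 11 and 12 only)
Why: Me2CuLi (from 10 and CuI) complexes the strained C3=C9 enone and transfers methyl to C3 with relief of cyclobutene strain while Me3SiCl traps the C9=C13 enolate as 11, and DMDO then epoxidises this enol ether so that mild acid opens silyloxy oxirane 12 to ketol 13. The closest known chemistry is chlorosilane-accelerated cuprate addition to fully substituted bicyclic enones followed by Rubottom oxidation of the trapped enol ether, and the cyclobutene-fused acceptor is only a more reactive member of that class. No ring is closed. C3 is set by substrate control, because C5 and C7 of the cis-fused ring A hang over one face of the planar cyclobutene and methyl therefore enters from the face that carries only H4 and H8. C9 is set by ring strain, because oxygen delivered to the other face would leave ring C trans-fused to the cyclobutane, so O10 ends cis to the new methyl and ring C folds toward ring A (cis-syn-cis). The step needs 1,4- over 1,2-addition (soft cuprate plus chlorosilane), facial control (ring A shielding) and oxidation of the electron-rich enol ether in preference to the C5=C6 olefin (one equivalent of DMDO at −78 °C).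

Step 8
Reactants: 13 C3-methyl C9-hydroxy tricyclic C13 ketone
Product: 16 C1,C9-dihydroxy ketone, via bis-silyl enol ether 14 (not isolated), via C1–C13 silyloxy epoxide 15 (not isolated)
Conditions: Me3SiOTf, Et3N, CH2Cl2, 0 °C; pentane, filtration; DMDO (1.05 equiv), acetone/CH2Cl2, −78 °C; citric acid, MeOH/H2O, rt
Reagents that add atoms: dimethyldioxirane, CC1(C)OO1; trimethylsilyl trifluoromethanesulfonate, C[Si](C)(C)OS(=O)(=O)C(F)(F)F (in 14 and 15 only)
Why: Soft enolisation caps the C9 hydroxyl and gives the only possible enol ether (C13=C1) without ever forming a C9 alkoxide, and Rubottom oxidation then delivers oxygen to C1 from the convex face of ring C, the concave face being closed by ring A, which sets C1.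

Step 9
Reactants: 16 C1,C9-dihydroxy ketone
Product: 17 C1 silyl ether
Conditions: TBSCl, imidazole, DMF, rt
Reagents that add atoms: tert-butyl(chloro)dimethylsilane, CC(C)(C)[Si](C)(C)Cl
Why: Silylation under imidazole catalysis should take the secondary C1 hydroxyl and leave the hindered tertiary C9 hydroxyl free.

Step 10
Reactants: 18 ethyl 2-(diethoxyphosphoryl)acrylate; 19 (4-methoxyphenyl)methanol
Product: 20 alkoxymethyl phosphonoacetate
Conditions: KOtBu (5 mol%), THF, 0 °C → rt
Reagents that add atoms: none
Why: Base-catalysed oxa-Michael addition of the benzylic alcohol to the doubly activated vinylphosphonate; the new centre is racemic and is lost in step 13.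

Step 11
Reactants: 20 alkoxymethyl phosphonoacetate
Product: 21 phosphono acid
Conditions: LiOH, THF/H2O, 0 °C; 1 M HCl
Reagents that add atoms: lithium hydroxide, [Li+].[OH-]
Why: Saponification of the carboxylic ester at 0 °C should leave the phosphonate diester and the benzyl ether untouched.

Step 12
Reactants: 17 C1 silyl ether; 21 phosphono acid
Product: 22 C9 phosphonoacetate ester
Conditions: DCC, DMAP (cat.), CH2Cl2, 0 °C → rt
Reagents that add atoms: none
Why: Steglich esterification, in which carbodiimide activation of an α-phosphono acid passes through a phosphonoketene that acylates hindered tertiary alcohols; the two epimers at the phosphonate carbon converge in step 13.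

Step 13
Reactants: 22 C9 phosphonoacetate ester
Product: 23 butenolide with C12 benzyloxymethyl group
Conditions: LiCl, DBU, MeCN, 0 °C → rt
Reagents that add atoms: none
Why: Intramolecular Horner–Wadsworth–Emmons olefination onto the C13 ketone closes the five-membered lactone with C12=C13 fixed by the ring, and the exo C1 silyl ether is the more stable epimer under the base.

Step 14
Reactants: 23 butenolide with C12 benzyloxymethyl group
Product: 24 C12 hydroxymethyl butenolide
Conditions: DDQ, CH2Cl2/aq. buffer (pH 7), 0 °C
Reagents that add atoms: none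
Why: Oxidative cleavage of the 4-methoxybenzyl ether by benzylic hydride abstraction, which leaves the olefins, silyl ether and lactone alone.

Step 15
Reactants: 24 C12 hydroxymethyl butenolide
Product: 26 C5 allylic alcohol, via C5 hydroperoxide 25 (not isolated)
Conditions: O2, 5,10,15,20-tetraphenylporphyrin (cat.), visible light, CH2Cl2, 0 °C; then PPh3, rt
Reagents that add atoms: dioxygen, O=O
Why: Schenck ene reaction, in which singlet oxygen attacks the open exo face of the C5=C6 olefin, bonds to C5 and takes the exo hydrogen of C7 (taking the bridgehead C4–H would create a ring-fusion olefin), so C5–O is set exo and the olefin moves to C6=C7 before phosphine reduction of the hydroperoxide.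

Step 16
Reactants: 26 C5 allylic alcohol
Product: 27 diacetate
Conditions: Ac2O, pyridine, DMAP (cat.), CH2Cl2, 0 °C → rt
Reagents that add atoms: acetic anhydride, CC(=O)OC(C)=O
Why: Standard acylation of the secondary C5 and primary C12–CH2 hydroxyls, the only free hydroxyls present.

Step 17
Reactants: 27 diacetate
Product: 28 C7 ketone
Conditions: PdCl2 (20 mol%), CuCl, O2 (1 atm), DMF/H2O (7:1), 40 °C
Reagents that add atoms: water, O
Why: Wacker–Tsuji oxidation of an internal olefin, in which the allylic C5 acetate directs oxypalladation to the distal carbon C7 and so gives the β-acetoxy ketone.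

Step 18
Reactants: 28 C7 ketone
Product: 29 C7 methylene compound
Conditions: Zn, CH2Br2, TiCl4, THF/CH2Cl2, 0 °C → rt
Reagents that add atoms: dibromomethane, BrCBr
Why: Takai–Lombardo methylenation uses a non-basic zinc–titanium carbenoid, so the β-acetoxy ketone should not eliminate and the esters and lactone are not attacked.

Step 19
Reactants: 29 C7 methylene compound
Product: 31 C7 tertiary alcohol, via C7 hydroperoxide 30 (not isolated)
Conditions: Co(acac)2 (20 mol%), PhSiH3, O2 (1 atm), THF/i-PrOH, rt; then PPh3
Reagents that add atoms: dioxygen, O=O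
Why: Mukaiyama hydration, in which hydrogen-atom transfer to the methylene carbon gives the tertiary C7 radical and oxygen traps it on the exo face of ring A (the concave face is covered by ring C), so C7 gets hydroxyl exo and methyl endo.

Step 20
Reactants: 31 C7 tertiary alcohol
Product: 32 C1 alcohol
Conditions: HF·pyridine, THF/pyridine, 0 °C → rt
Reagents that add atoms: none
Why: Fluoride cleavage of the secondary silyl ether under mildly acidic, non-basic conditions should keep both acetates and the tertiary alcohol in place.

Step 21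
Reactants: 32 C1 alcohol; 33 tiglic acid
Product: 35 CNP0210373.1, via mixed anhydride 34 (not isolated)
Conditions: 33, 2,4,6-trichlorobenzoyl chloride, Et3N, toluene, rt; then 32, DMAP, rt
Reagents that add atoms: 2,4,6-trichlorobenzoyl chloride, O=C(Cl)c1c(Cl)cc(Cl)cc1Cl (in 34 only)
Why: Yamaguchi esterification should acylate the secondary allylic C1 hydroxyl and not the tertiary C7 hydroxyl, with the (E) geometry of the tiglate carried over from 33.

Compound list
1 | (1R,5S)-bicyclo[3.2.0]hept-2-en-6-one (carbonyl carbon = C9, its CH2 = C3, bridgeheads = C4 and C8) | O=C1C[C@@H]2C=CC[C@H]12 | starting material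
2 | N,N-dimethylhydrazone of 1 (C=N geometry not controlled; C4, C8 as in 1) | CN(C)N=C1C[C@@H]2C=CC[C@H]12 | intermediate
3 | 2-(2-bromoethyl)-1,3-dioxolane | BrCCC1OCCO1 | starting material
4 | N,N-dimethylhydrazone of 5 (not isolated) | CN(C)N=C1[C@@H](CCC2OCCO2)[C@@H]3C=CC[C@H]13 | intermediate
5 | 7-exo-[2-(1,3-dioxolan-2-yl)ethyl]bicyclo[3.2.0]hept-2-en-6-one (chain on C3, trans to ring A; C4, C8 as in 1) | O=C1[C@@H](CCC2OCCO2)[C@@H]3C=CC[C@H]13 | intermediate
6 | 7-[2-(1,3-dioxolan-2-yl)ethyl]bicyclo[3.2.0]hepta-2,6-dien-6-yl trifluoromethanesulfonate (C3=C9 enol triflate; cis ring fusion as in 1) | O=S(=O)(OC1=C(CCC2OCCO2)[C@@H]3C=CC[C@H]13)C(F)(F)F | intermediate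
7 | 3-[6-(trifluoromethanesulfonyloxy)bicyclo[3.2.0]hepta-2,6-dien-7-yl]propanal (cis ring fusion as in 1) | O=CCCC1=C(OS(=O)(=O)C(F)(F)F)[C@H]2CC=C[C@@H]12 | intermediate
8 | tricyclic allylic alcohol: ring C closed, C13 carbinol (both epimers), C3=C9 and C5=C6 olefins, H4/H8 cis | OC1CCC2=C1[C@H]3CC=C[C@@H]23 | intermediate
9 | tricyclic enone (key-step precursor): C13 ketone, C3=C9 cyclobutene shared with ring C, C5=C6 olefin, H4/H8 cis as in 1 | O=C1CCC2=C1[C@H]3CC=C[C@@H]23 | intermediate
10 | methyllithium | [Li]C | starting material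
11 | trimethylsilyl enol ether (C9=C13–OSiMe3), C3 methyl anti to ring A (not isolated) | C[Si](C)(C)OC1=C2[C@H]3CC=C[C@H]3[C@@]2(C)CC1 | intermediate
12 | 13-trimethylsilyloxy 9,13-epoxide, epoxide oxygen on the methyl face (not isolated) | C[Si](C)(C)O[C@]12CC[C@]3(C)[C@@H]4C=CC[C@@H]4[C@]13O2 | intermediate
13 | C3-methyl C9-hydroxy tricyclic C13 ketone (key-step product): methyl and hydroxyl cis, on the face opposite ring A; rings cis-syn-cis; C5=C6 olefin | O=C1CC[C@]2(C)[C@@H]3C=CC[C@@H]3[C@]12O | intermediate
14 | 9-O-trimethylsilyl C13=C1 trimethylsilyl enol ether of 13 (not isolated) | C[Si](C)(C)OC1=CC[C@]2(C)[C@@H]3C=CC[C@@H]3[C@]12O[Si](C)(C)C | intermediate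
15 | 1,13-epoxide of 14, epoxide oxygen on the convex face of ring C (not isolated) | C[Si](C)(C)O[C@]12O[C@H]1C[C@]3(C)[C@@H]4C=CC[C@@H]4[C@]23O[Si](C)(C)C | intermediate
16 | C1,C9-dihydroxy C13 ketone, C1–OH exo (cis to C3–CH3 and C9–OH) | O=C1[C@@H](O)C[C@]2(C)[C@@H]3C=CC[C@@H]3[C@]12O | intermediate
17 | C1 tert-butyldimethylsilyl ether of 16 (C9–OH free) | O=C1[C@@H](O[Si](C)(C)C(C)(C)C)C[C@]2(C)[C@@H]3C=CC[C@@H]3[C@]12O | intermediate
18 | ethyl 2-(diethoxyphosphoryl)prop-2-enoate | C=C(C(=O)OCC)P(=O)(OCC)OCC | starting material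
19 | (4-methoxyphenyl)methanol | COc1ccc(CO)cc1 | starting material
20 | ethyl 2-(diethoxyphosphoryl)-3-[(4-methoxyphenyl)methoxy]propanoate (racemic) | CCOC(=O)C(COCc1ccc(OC)cc1)P(=O)(OCC)OCC | intermediate
21 | 2-(diethoxyphosphoryl)-3-[(4-methoxyphenyl)methoxy]propanoic acid (racemic) | OC(=O)C(COCc1ccc(OC)cc1)P(=O)(OCC)OCC | intermediate
22 | C9 ester of 17 with acid 21 (both epimers at the phosphonate carbon) | O=C1[C@@H](O[Si](C)(C)C(C)(C)C)C[C@]2(C)[C@@H]3C=CC[C@@H]3[C@]12OC(=O)C(COCc4ccc(OC)cc4)P(=O)(OCC)OCC | intermediate
23 | tetracyclic butenolide: lactone C9–O10–C11(=O)–C12=C13, C12–CH2O(4-methoxybenzyl), C1–OTBS exo, C5=C6 olefin | CC(C)(C)[Si](C)(C)O[C@H]1C[C@]2(C)[C@@H]3C=CC[C@@H]3[C@@]23OC(=O)C(COCc4ccc(OC)cc4)=C13 | intermediate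
24 | C12 hydroxymethyl butenolide (C1–OTBS, C5=C6 olefin) | CC(C)(C)[Si](C)(C)O[C@H]1C[C@]2(C)[C@@H]3C=CC[C@@H]3[C@@]23OC(=O)C(CO)=C13 | intermediate
25 | C5 exo-hydroperoxide with C6=C7 olefin (not isolated) | CC(C)(C)[Si](C)(C)O[C@H]1C[C@]2(C)[C@@H]3[C@@H](OO)C=C[C@@H]3[C@@]23OC(=O)C(CO)=C13 | intermediate
26 | C5 exo-alcohol with C6=C7 olefin, C12–CH2OH, C1–OTBS | CC(C)(C)[Si](C)(C)O[C@H]1C[C@]2(C)[C@@H]3[C@@H](O)C=C[C@@H]3[C@@]23OC(=O)C(CO)=C13 | intermediate
27 | diacetate of 26 (C5–OAc, C12–CH2OAc) | CC(C)(C)[Si](C)(C)O[C@H]1C[C@]2(C)[C@@H]3[C@@H](OC(C)=O)C=C[C@@H]3[C@@]23OC(=O)C(COC(C)=O)=C13 | intermediate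
28 | C7 ketone (C5–OAc exo, C6 methylene) | CC(C)(C)[Si](C)(C)O[C@H]1C[C@]2(C)[C@@H]3[C@@H](OC(C)=O)CC(=O)[C@@H]3[C@@]23OC(=O)C(COC(C)=O)=C13 | intermediate
29 | C7 exocyclic methylene compound | CC(C)(C)[Si](C)(C)O[C@H]1C[C@]2(C)[C@@H]3[C@@H](OC(C)=O)CC(=C)[C@@H]3[C@@]23OC(=O)C(COC(C)=O)=C13 | intermediate
30 | C7 tertiary hydroperoxide, OOH exo and CH3 endo (not isolated) | CC(C)(C)[Si](C)(C)O[C@H]1C[C@]2(C)[C@@H]3[C@@H](OC(C)=O)C[C@@](C)(OO)[C@@H]3[C@@]23OC(=O)C(COC(C)=O)=C13 | intermediate
31 | C7 tertiary alcohol (OH exo, CH3 endo), C1–OTBS | CC(C)(C)[Si](C)(C)O[C@H]1C[C@]2(C)[C@@H]3[C@@H](OC(C)=O)C[C@@](C)(O)[C@@H]3[C@@]23OC(=O)C(COC(C)=O)=C13 | intermediate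
32 | C1 alcohol (C1–OH exo, C7–OH free, both acetates in place) | O[C@H]1C[C@]2(C)[C@@H]3[C@@H](OC(C)=O)C[C@@](C)(O)[C@@H]3[C@@]23OC(=O)C(COC(C)=O)=C13 | intermediate
33 | (E)-2-methylbut-2-enoic acid (tiglic acid) | C/C=C(\C)C(=O)O | starting material
34 | (E)-2-methylbut-2-enoic 2,4,6-trichlorobenzoic anhydride (not isolated) | C/C=C(\C)C(=O)OC(=O)c1c(Cl)cc(Cl)cc1Cl | intermediate
35 | CNP0210373.1 | C/C=C(\C)C(=O)O[C@H]1C[C@]2(C)[C@@H]3[C@@H](OC(C)=O)C[C@@](C)(O)[C@@H]3[C@@]23OC(=O)C(COC(C)=O)=C13 | target

Total step count: 21 steps. Longest linear sequence: 19 steps (steps 1–9 and 12–21); steps 10–11 make the phosphonate reagent.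

Steps most likely to fail

Step 7. Oxygen transfer to the C5=C6 olefin may compete with oxidation of the enol ether, the enol ether may be lost to moisture before it is oxidised, and the 1-acylcyclobutanol may ring-expand during desilylation. The fallback replaces electrophilic epoxidation by hydroxylation of the metal enolate. It sets out from crude silyl enol ether 11: MeLi (THF, 0 °C) cleaves the O–Si bond to give the lithium enolate F1, which is hydroxylated at −78 °C with 2-(phenylsulfonyl)-3-phenyloxaziridine, a reagent that does not touch isolated olefins. A buffered NH4Cl quench comes back to the route at ketol 13, with oxygen again forced onto the methyl face by the cis ring fusion.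

Step 5. The alkenylchromium intermediate may be protonated or reduced faster than it adds, because closure builds a tetrasubstituted cyclobutene shared by two rings; wrong-way enolisation in step 3 would feed the same failure. The fallback makes the C9–C13 bond by acyl-anion chemistry on the intact cyclobutanone and needs no triflate. It sets out from ketone 5: acid hydrolysis of the dioxolane gives the keto-aldehyde F2. A carbene generated from 3-benzyl-5-(2-hydroxyethyl)-4-methylthiazolium chloride and Et3N then adds the aldehyde carbon to the strained C9 ketone (intramolecular crossed benzoin) to give the tertiary ketol F3. Syn-dehydration with methyl N-(triethylammoniosulfonyl)carbamate, for which only C3–H is cis to the C9 hydroxyl, comes back to the route at enone 9.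

Step 17. Oxypalladation of the hindered C6=C7 olefin may be slow or unselective, reduced palladium may ionise the allylic acetates, and the β-acetoxy ketone may lose acetic acid. The fallback makes the C7 carbonyl first and adds the C5 oxygen afterwards by conjugate chemistry. It sets out from butenolide 23: SeO2/t-BuOOH oxidises the C7 methylene (ene reaction then [2,3]-shift, the bridgehead C4–H not being engaged) to the C7 allylic alcohol F4, and Dess–Martin oxidation gives the cyclopentenone F5. t-BuOOH/DBU epoxidises the enone from the exo face to the epoxy ketone F6, and sodium phenylselenide (from PhSeSePh and NaBH4, with AcOH in EtOH) cleaves the C6–O bond reductively to the β-hydroxy ketone F7 with C5–OH exo. DDQ then removes the 4-methoxybenzyl group to give the diol ketone F8, and acetylation (Ac2O, pyridine) comes back to the route at ketone 28.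

Further compounds
F1 | step 7 | lithium enolate of the C3-methyl ketone (C9=C13–OLi) | [Li]OC1=C2[C@H]3CC=C[C@H]3[C@@]2(C)CC1
F2 | step 5 | 3-(6-oxobicyclo[3.2.0]hept-2-en-7-yl)propanal (keto-aldehyde, chain exo) | O=C1[C@@H](CCC=O)[C@@H]2C=CC[C@H]12
F3 | step 5 | C9-hydroxy C13 ketone with C3–H (benzoin adduct, C3–H and C9–OH cis, ring C anti to ring A expected) | O=C1CC[C@H]2[C@@H]3C=CC[C@@H]3[C@@]12O
F4 | step 17 | C7 exo-allylic alcohol of 23 (C5=C6 olefin kept) | CC(C)(C)[Si](C)(C)O[C@H]1C[C@]2(C)[C@@H]3C=C[C@@H](O)[C@@H]3[C@@]23OC(=O)C(COCc4ccc(OC)cc4)=C13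
F5 | step 17 | ring A cyclopentenone (C7 ketone, C5=C6 olefin) | CC(C)(C)[Si](C)(C)O[C@H]1C[C@]2(C)[C@@H]3C=CC(=O)[C@@H]3[C@@]23OC(=O)C(COCc4ccc(OC)cc4)=C13
F6 | step 17 | C5,C6 exo-epoxy C7 ketone | CC(C)(C)[Si](C)(C)O[C@H]1C[C@]2(C)[C@@H]3[C@H]4O[C@H]4C(=O)[C@@H]3[C@@]23OC(=O)C(COCc5ccc(OC)cc5)=C13
F7 | step 17 | C5 exo-hydroxy C7 ketone (4-methoxybenzyl ether kept) | CC(C)(C)[Si](C)(C)O[C@H]1C[C@]2(C)[C@@H]3[C@@H](O)CC(=O)[C@@H]3[C@@]23OC(=O)C(COCc4ccc(OC)cc4)=C13
F8 | step 17 | C5 exo-hydroxy C7 ketone with C12–CH2OH | CC(C)(C)[Si](C)(C)O[C@H]1C[C@]2(C)[C@@H]3[C@@H](O)CC(=O)[C@@H]3[C@@]23OC(=O)C(CO)=C13
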